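**Retrosynthetic overview**
1. The C12–OH comes from a terminal allylic C–H hydroxylation of the farnesyl analogue in the last step. The C2=C3 enone comes from dehydrogenating the saturated ketone, which deliberately erases the C3–H(Me) relay stereocentre.
2. The oxirane is the only ring formed, and it is formed late. It comes from a hydroxyl-directed nucleophilic epoxidation of a 4-hydroxy-2-farnesyl-5-methylcyclohexenone. The carbocycle is bought.
3. Key step: the C4–O bond is made by anodic vinylogous hydroxylation of the linear silyl dienol ether, trans to the bought methyl centre.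
4. The ring–chain bond C6–C1′ is made by alkylating an allyl β-keto ester with farnesyl bromide, followed by decarboxylative dehydrogenation to the 2-farnesyl enone.
5. All chirality originates from (R)-3-methylcyclohexanone, which is pulegone-derived.

Assumption: (R)-(+)-3-methylcyclohexanone, diallyl carbonate and (2E,6E)-farnesyl bromide are commercial. Ring atoms use the target cyclohexenone numbering (C1 = C=O, C3 = C–Me, C4 = C–O, C5/C6 = oxirane, C6 bears the chain). "Farnesyl" means (2E,6E)-3,7,11-trimethyldodeca-2,6,10-trien-1-yl.

**Step 1**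
Reactants: 1 (R)-3-methylcyclohexanone; 2 diallyl carbonate
Product: 3 allyl (4R)-4-methyl-2-oxocyclohexane-1-carboxylate (keto/enol, C1 epimers)
Conditions: NaH, THF, reflux
Reagents that add atoms: diallyl carbonate (2), C=CCOC(=O)OCC=C
Why: Claisen-type C-acylation under thermodynamic control goes to the less hindered α-carbon (C6, remote from the methyl) and is driven by formation of the stabilised β-keto ester enolate, while the non-enolisable methyl stereocentre is untouched.

**Step 2**
Reactants: 3; 4 (2E,6E)-farnesyl bromide
Product: 5 allyl (4R)-1-farnesyl-4-methyl-2-oxocyclohexane-1-carboxylate (mixture at C1)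
Conditions: K2CO3, acetone, 50 °C
Reagents that add atoms: farnesyl bromide (4), BrC/C=C(\C)CC/C=C(\C)CCC=C(C)C
Why: SN2 C-alkylation of the soft β-keto ester enolate with a primary allylic bromide forms C6–C1′ with both E-olefins retained, and the new quaternary centre is irrelevant because it becomes sp2 in step 3.

**Step 3**
Reactants: 5
Product: 6 (5R)-2-farnesyl-5-methylcyclohex-2-en-1-one
Conditions: Pd(OAc)2 (5 mol %), dppe (5 mol %), MeCN, 80 °C
Reagents that add atoms: none
Why: In the Tsuji decarboxylation–dehydrogenation, ionisation of the allyl ester, loss of CO2 and β-hydride elimination from the Pd enolate toward the ring CH2 give the α-substituted endocyclic enone regiospecifically, with propene as by-product.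

**Step 4**
Reactants: 6
Product: 7 triisopropyl{[(5S)-2-farnesyl-5-methylcyclohexa-1,3-dien-1-yl]oxy}silane (same spatial arrangement at the methyl carbon; the descriptor changes only through CIP priorities)
Conditions: t-BuOK, THF, 0 °C, 30 min; TIPSOTf, −78 °C
Reagents that add atoms: TIPSOTf, CC(C)[Si](C(C)C)(C(C)C)OS(=O)(=O)C(F)(F)F
Why: Thermodynamic γ-deprotonation gives the equilibrated, through-conjugated potassium dienolate (the species exploited in deconjugative enone alkylation), and O-silylation then delivers the linear 1-silyloxy-1,3-diene without touching the stereocentre.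

**Step 5 (key step)**
Reactants: 7
Product: 8 (4R,5S)-2-farnesyl-4-hydroxy-5-methylcyclohex-2-en-1-one (OH and Me trans)
Conditions: graphite(+)|Pt(−), undivided cell, +0.95 V vs Ag/AgCl (ca. 2.1 F/mol), n-Bu4NBF4, NaHCO3, MeCN/THF/H2O 6:3:1, 0 °C, Ar
Reagents that add atoms: water, O
Why: Proposed new method: potential-gated anodic vinylogous hydroxylation (an "electrochemical vinylogous Rubottom"); the silyloxydiene (Ep about +1.0 V) is oxidised roughly 0.8 V below the trisubstituted chain olefins (about +1.9 V), so only the ring loses an electron; water adds to the open diene terminus C4, because attack at C6 is blocked by the chain and would forfeit allyl stabilisation; the resulting 1-silyloxyallyl radical is oxidised at once to the silyloxocarbenium ion, which sheds the TIPS group to give the enone; the bulky TIPS group slows Si–O mesolysis, and the weak bicarbonate buffer disfavours radical-cation deprotonation and aromatisation; the C4–O bond forms anti to the pseudoaxial methyl, the same torsional bias that makes trapping of 3-substituted cyclohexanone enolates trans-selective (estimated dr about 6:1, minor cis isomer removed by chromatography); closest known reaction types are Shono-type anodic α-oxygenation of enol ethers and acetates, anodic enol-ether umpolung, and the peracid vinylogous Rubottom oxidation, which cannot be used here because of the triene.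

**Step 6**
Reactants: 8
Product: 9 (1R,4S,5R,6R)-1-farnesyl-5-hydroxy-4-methyl-7-oxabicyclo[4.1.0]heptan-2-one (oxirane O syn to OH, anti to Me)
Conditions: t-BuOOH (decane), Triton B (0.2 equiv), THF, 0 °C
Reagents that add atoms: tert-butyl hydroperoxide, CC(C)(C)OO
Why: Weitz–Scheffer nucleophilic epoxidation touches only the enone C=C, and axial attack at C5 trans to the C3-methyl (the carvone / 5-substituted cyclohexenone rule) is reinforced by hydrogen-bond delivery from the pseudoequatorial C4–OH, so this matched control sets C5 and C6 syn to the C4 oxygen.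

**Step 7**
Reactants: 9
Product: 10 (1R,2R,3S,6R)-6-farnesyl-3-methyl-5-oxo-7-oxabicyclo[4.1.0]heptan-2-yl acetate
Conditions: Ac2O, pyridine, DMAP (cat.), CH2Cl2, 0 °C
Reagents that add atoms: acetic anhydride, CC(=O)OC(C)=O
Why: This is a DMAP-catalysed acylation of the only hydroxyl, and because a syn-epoxy alcohol cannot undergo Payne migration, no stereocentre is disturbed.

**Step 8**
Reactants: 10
Product: 11 (1R,2R,6R)-6-farnesyl-3-methyl-5-oxo-7-oxabicyclo[4.1.0]hept-3-en-2-yl acetate
Conditions: LiHMDS (1.05 equiv), THF, −78 °C; PhS(Cl)=N-t-Bu, −78 °C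
Reagents that add atoms: none
Why: In the Mukaiyama one-pot dehydrogenation the ketone can enolise only toward C2 (C6 is quaternary), so sulfur attack on that enolate and intramolecular syn-elimination with the cis C3–H install C2=C3, erasing the relay centre C3 and leaving C4–C6 untouched.

**Step 9**
Reactants: 11
Product: 12 yanuthone L, (1R,2R,6R)-6-[(2E,6E,10E)-12-hydroxy-3,7,11-trimethyldodeca-2,6,10-trien-1-yl]-3-methyl-5-oxo-7-oxabicyclo[4.1.0]hept-3-en-2-yl acetate
Conditions: SeO2 (0.3 equiv), t-BuOOH (2 equiv), salicylic acid (0.1 equiv), CH2Cl2, 0 °C to rt, stopped at about 60 % conversion, 11 recycled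
Reagents that add atoms: selenium dioxide, O=[Se]=O (delivers the O); tert-butyl hydroperoxide, CC(C)(C)OO (terminal oxidant)
Why: Catalytic SeO2/t-BuOOH allylic hydroxylation (ene reaction, then [2,3]-shift) selects the E-methyl of the terminal, least hindered and most electron-rich isopropylidene of farnesyl chains, and it ignores the electron-poor enone and its methyl.

**Compound list**
1 | (R)-3-methylcyclohexanone | C[C@@H]1CCCC(=O)C1 | starting material
2 | diallyl carbonate | C=CCOC(=O)OCC=C | starting material
3 | allyl (4R)-4-methyl-2-oxocyclohexane-1-carboxylate | C[C@@H]1CCC(C(=O)OCC=C)C(=O)C1 | intermediate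
4 | (2E,6E)-farnesyl bromide | BrC/C=C(\C)CC/C=C(\C)CCC=C(C)C | starting material
5 | allyl (4R)-1-farnesyl-4-methyl-2-oxocyclohexane-1-carboxylate | C[C@@H]1CCC(C/C=C(\C)CC/C=C(\C)CCC=C(C)C)(C(=O)OCC=C)C(=O)C1 | intermediate
6 | (5R)-2-farnesyl-5-methylcyclohex-2-en-1-one | C[C@@H]1CC=C(C/C=C(\C)CC/C=C(\C)CCC=C(C)C)C(=O)C1 | intermediate
7 | TIPS dienol ether, (5S)-2-farnesyl-5-methyl-1-(triisopropylsilyloxy)cyclohexa-1,3-diene | C[C@@H]1C=CC(C/C=C(\C)CC/C=C(\C)CCC=C(C)C)=C(O[Si](C(C)C)(C(C)C)C(C)C)C1 | intermediate
8 | (4R,5S)-2-farnesyl-4-hydroxy-5-methylcyclohex-2-en-1-one | O[C@@H]1[C@@H](C)CC(=O)C(C/C=C(\C)CC/C=C(\C)CCC=C(C)C)=C1 | intermediate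
9 | (1R,4S,5R,6R)-1-farnesyl-5-hydroxy-4-methyl-7-oxabicyclo[4.1.0]heptan-2-one | O[C@@H]1[C@@H](C)CC(=O)[C@]2(C/C=C(\C)CC/C=C(\C)CCC=C(C)C)O[C@H]12 | intermediate
10 | (1R,2R,3S,6R)-6-farnesyl-3-methyl-5-oxo-7-oxabicyclo[4.1.0]heptan-2-yl acetate | CC(=O)O[C@@H]1[C@@H](C)CC(=O)[C@]2(C/C=C(\C)CC/C=C(\C)CCC=C(C)C)O[C@H]12 | intermediate
11 | (1R,2R,6R)-6-farnesyl-3-methyl-5-oxo-7-oxabicyclo[4.1.0]hept-3-en-2-yl acetate | CC(=O)O[C@@H]1C(C)=CC(=O)[C@]2(C/C=C(\C)CC/C=C(\C)CCC=C(C)C)O[C@H]12 | intermediate
12 | yanuthone L | CC(=O)O[C@@H]1C(C)=CC(=O)[C@]2(C/C=C(\C)CC/C=C(\C)CC/C=C(\C)CO)O[C@H]12 | target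

**Total step count:** 9. **Longest linear sequence:** 9 (from 1).

**Steps most likely to fail**
1. **Step 5 (proposed new anodic γ-hydroxylation).**
   - Risks: radical-cation deprotonation leading to 2-farnesyl-5-methylphenol, premature Si–O cleavage, and modest trans/cis ratio.
   - Fallback (known chemistry): switch from electron transfer to pericyclic oxygen transfer. Run a tetraphenylporphyrin-sensitised singlet-oxygen [4+2] on silyloxydiene 7 at −78 °C with a metered O2 dose, then reduce with PPh3 to obtain 8. Electron-rich s-cis dienes are known to outcompete trisubstituted olefins.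
2. **Step 4 (linear versus cross-conjugated enolisation).**
   - Risk: the cross-conjugated 2-silyloxydiene forms instead, and that isomer would only aromatise on oxidation.
   - Fallback: change the activated species. Condense 6 with pyrrolidine to give the thermodynamically linear dienamine, which oxidises at about +0.4 V, and hydrolyse after the γ-oxygenation to reach 8.
3. **Step 9 (late-stage SeO2 hydroxylation).**
   - Risks: moderate conversion, over-oxidation to the enal, and oxidation at an internal methyl.
   - Fallback: move from late C–H oxidation to a building-block strategy. Prepare (2E,6E,10E)-12-(TBSO)farnesyl bromide from farnesyl acetate (SeO2/t-BuOOH; TBSCl; K2CO3/MeOH; CBr4/PPh3). Use it in step 2 and finish with HF·pyridine instead of SeO2.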